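Cuts: (a) the E-alkene between ring A C5 and ring B C6 (Heck); (b) C2–C3 in ring A and in ring B (carbene C–H insertion); (c) ring B C3–C3a (aryl Grignard addition) and the bond from ring C C4 to ring B C3 (formylation of a C4 triflate); (d) in ring C the C3–aryl bond (decarboxylative arylation) and C3–C3a (ring contraction).
Enabling feature: the benzo part of ring C carries O1 at C7a, oxygen at C6 and a C4 position that can be carried as oxygen. This is the phloroglucinol pattern of the A ring of a 5,7-dioxygenated flavanone, and the flavanone pyranone (O1, C2, C3, C4, C4a, C8a) holds exactly one ring carbon more than the dihydrofuran (O1, C2, C3, C3a, C7a).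
Forward order: chromone, (2S)-flavanone, contraction to the ring C ester, C3 aryl group, C4 aldehyde. Ring B is then grown on that aldehyde, ring A is made separately, and the halves are joined by a Heck reaction before ninefold demethylation.
Stereochemistry: ring C C2 comes from an asymmetric rhodium-catalysed conjugate addition, and C3 is relayed trans from it in both the contraction and the radical arylation. C3 of rings A and B comes from asymmetric dirhodium catalysis, their C2 centres from acid equilibration to trans, and the alkene geometry from the Heck step.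

Key step: step 4

Assumption: the sense of induction in steps 3 and 21 is taken from the accepted models of each reaction class ((S)-biaryl bisphosphine on rhodium gives 2S in 7, Rh2(S-PTAD)4 gives 3S in ring A); both antipodes of each ligand are available, so a reversed sense would be met by exchanging them. Step 15 is written for the catalyst antipode that gives 3R in ring B.

Step 1
Reactants: 1 1-(2,6-dihydroxy-4-methoxyphenyl)ethan-1-one; 2 benzyl bromide
Product: 3 1-[2-(benzyloxy)-6-hydroxy-4-methoxyphenyl]ethan-1-one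
Conditions: BnBr (1.0 equiv), K2CO3, acetone, reflux
Reagents that add atoms: none
Why: Williamson etherification of a symmetric diol should stop after one alkylation, because the remaining phenol is tied up in a hydrogen bond to the acetyl carbonyl.

Step 2
Reactants: 3 mono-benzyl acetophenone
Product: 5 5-(benzyloxy)-7-methoxy-4H-chromen-4-one, via enaminone 4 (not isolated)
Conditions: Me2NCH(OMe)2, toluene, 100 °C; concentrate; aq HCl, CH2Cl2, 40 °C
Reagents that add atoms: N,N-dimethylformamide dimethyl acetal, COC(OC)N(C)C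
Why: This is the standard enaminone route to 2,3-unsubstituted chromones, in which the acetyl CH3 condenses with the amide acetal and acid then drives addition of the ortho phenol with loss of dimethylamine.

Step 3
Reactants: 5 5-(benzyloxy)-7-methoxychromone; 6 4-methoxyphenylboronic acid
Product: 7 (2S)-5-(benzyloxy)-7-methoxy-2-(4-methoxyphenyl)chroman-4-one
Conditions: [Rh(OH)(cod)]2 (1.5 mol %), (S)-MeO-F12-BIPHEP (3.3 mol %), toluene/H2O, rt
Reagents that add atoms: none
Why: This is a Hayashi–Miyaura-type asymmetric 1,4-addition of an arylboronic acid to a chromone, known for 5,7-dioxygenated chromones, in which the chiral bisphosphine shields one face of C2 to set 2S and the near-neutral room-temperature medium should prevent retro-oxa-Michael opening of the flavanone.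

Step 4
Reactants: 7 (2S)-flavanone
Product: 9 methyl (2S,3S)-4-(benzyloxy)-6-methoxy-2-(4-methoxyphenyl)-2,3-dihydrobenzofuran-3-carboxylate, via enol ether 8 (not isolated)
Conditions: PhI(OAc)2 (1.1 equiv), H2SO4 (cat.), HC(OMe)3, 0 °C to rt; aqueous work-up
Reagents that add atoms: trimethyl orthoformate, COC(OC)OC
Why: Acid and orthoformate turn ketone 7 into enol ether 8, the electrophilic iodine of PhI(OAc)2 adds to C3 on the face away from the C2 aryl group, and methanol caps C4 as the dimethyl ketal. The equatorial C3–iodine bond then lies antiperiplanar to C4–C4a, so C4a shifts from C4 to C3 as iodobenzene leaves, and the dimethoxycarbenium ion left at the former C4 collapses to the methyl ester. This is the known oxidative 1,2-aryl-shift contraction of flavanones to trans-2-aryl-2,3-dihydrobenzofuran-3-carboxylates with hypervalent iodine in trimethyl orthoformate, which has also been run on non-racemic flavanones. The dihydrofuran of ring C is closed by migration (C4a–C4 is traded for C3a–C3, a six-membered ring becoming a five-membered one) and not by cyclisation of an open chain. C2 is untouched and stays S; C3 is set S by inversion at the iodine-bearing carbon (iodine trans to aryl becomes ester trans to aryl), backed by the thermodynamic trans preference of the epimerisable ester. The step needs fused-aryl rather than 2-anisyl migration, and the substrate secures this because C4a is ortho or para to three oxygen donors (O1, 5-OBn, 7-OMe) and because the diequatorial conformer aligns only the ring bond with the leaving group.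

Step 5
Reactants: 9 ring C methyl ester
Product: 10 (2S,3S)-4-(benzyloxy)-6-methoxy-2-(4-methoxyphenyl)-2,3-dihydrobenzofuran-3-carboxylic acid
Conditions: Me3SnOH, ClCH2CH2Cl, 80 °C; aq HCl wash
Reagents that add atoms: trimethyltin hydroxide, C[Sn](C)(C)O
Why: Neutral tin-hydroxide ester cleavage frees the acid without passing through the ester enolate, so neither C3 epimerisation nor E1cB loss of the ring phenoxide (which would erase C2) should intervene.

Step 6
Reactants: 10 ring C acid
Product: 11 1,3-dioxoisoindolin-2-yl (2S,3S)-4-(benzyloxy)-6-methoxy-2-(4-methoxyphenyl)-2,3-dihydrobenzofuran-3-carboxylate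
Conditions: N-hydroxyphthalimide, DIC, DMAP (cat.), CH2Cl2, rt
Reagents that add atoms: N-hydroxyphthalimide, O=C1c2ccccc2C(=O)N1O
Why: Steglich-type carbodiimide coupling is the routine way to make a redox-active N-acyloxyphthalimide ester and does not touch the ethers or the stereocentres.

Step 7
Reactants: 11 redox-active ester; 12 3,5-dimethoxyphenylmagnesium chloride (commercial THF solution)
Product: 14 (2S,3S)-4-(benzyloxy)-3-(3,5-dimethoxyphenyl)-6-methoxy-2-(4-methoxyphenyl)-2,3-dihydrobenzofuran, via arylzinc chloride 13 (not isolated)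
Conditions: 12, ZnCl2, LiCl, THF, 0 °C to rt; then 11, NiCl2·glyme (20 mol %), 4,4'-di-tert-butyl-2,2'-bipyridine (40 mol %), THF/DMF, rt
Reagents that add atoms: none
Why: In this nickel-catalysed decarboxylative Negishi-type arylation of a redox-active ester, electron transfer releases CO2 and phthalimide anion, and aryl-nickel captures the planar benzylic C3 radical on the face opposite the C2 anisyl group, which should give the trans (3S) isomer as with other cyclic radicals bearing a neighbouring substituent.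

Step 8
Reactants: 14 ring C benzyl ether
Product: 15 (2S,3S)-3-(3,5-dimethoxyphenyl)-6-methoxy-2-(4-methoxyphenyl)-2,3-dihydrobenzofuran-4-ol
Conditions: H2 (1 atm), Pd/C, EtOAc/MeOH, rt
Reagents that add atoms: none
Why: Catalytic hydrogenolysis cleaves the primary benzyl aryl ether far faster than the hindered secondary C2–O bond of the dihydrobenzofuran, so only the C4 phenol should be unmasked.

Step 9
Reactants: 15 ring C phenol
Product: 16 (2S,3S)-3-(3,5-dimethoxyphenyl)-6-methoxy-2-(4-methoxyphenyl)-2,3-dihydrobenzofuran-4-yl trifluoromethanesulfonate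
Conditions: Tf2O, pyridine, CH2Cl2, 0 °C
Reagents that add atoms: trifluoromethanesulfonic anhydride, O=S(=O)(OS(=O)(=O)C(F)(F)F)C(F)(F)F
Why: O-Sulfonylation of the only free hydroxyl is a standard phenol-to-triflate activation and turns the C4 oxygen into a cross-coupling handle.

Step 10
Reactants: 16 ring C triflate
Product: 17 (2S,3S)-3-(3,5-dimethoxyphenyl)-6-methoxy-2-(4-methoxyphenyl)-2,3-dihydrobenzofuran-4-carbaldehyde
Conditions: Pd(OAc)2 (5 mol %), dppp, CO (1 atm), Et3SiH, Et3N, DMF, 70 °C
Reagents that add atoms: carbon monoxide, [C-]#[O+]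
Why: This is a palladium-catalysed reductive carbonylation (formylation) of an aryl triflate, proceeding by oxidative addition to zerovalent palladium, CO insertion and hydride transfer from the silane, with a chelating bisphosphine as usual for electron-rich triflates.

Step 11
Reactants: 18 5-bromo-2-iodophenol; 19 4-methoxybenzyl chloride
Product: 20 4-bromo-1-iodo-2-[(4-methoxybenzyl)oxy]benzene
Conditions: K2CO3, DMF, 50 °C
Reagents that add atoms: none
Why: Williamson etherification installs the OCH2Ar unit whose CH2 carbon and anisyl ring later become C2 of ring B and its aryl group.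

Step 12
Reactants: 17 ring C aldehyde; 20 aryl iodide
Product: 22 {4-bromo-2-[(4-methoxybenzyl)oxy]phenyl}[(2S,3S)-3-(3,5-dimethoxyphenyl)-6-methoxy-2-(4-methoxyphenyl)-2,3-dihydrobenzofuran-4-yl]methanol (carbinol epimers), via aryl Grignard reagent 21 (not isolated)
Conditions: 20, i-PrMgCl·LiCl, THF, −20 °C; then 17, −20 °C to rt; aq NH4Cl
Reagents that add atoms: none
Why: Halogen–magnesium exchange with the turbo-Grignard reagent takes the carbon–iodine bond ortho to the ether oxygen in preference to the carbon–bromine bond, the aryl Grignard adds to the aldehyde, and the new carbinol centre is erased in the next step.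

Step 13
Reactants: 22 diaryl carbinol
Product: 23 {4-bromo-2-[(4-methoxybenzyl)oxy]phenyl}[(2S,3S)-3-(3,5-dimethoxyphenyl)-6-methoxy-2-(4-methoxyphenyl)-2,3-dihydrobenzofuran-4-yl]methanone
Conditions: Dess–Martin periodinane, CH2Cl2, rt
Reagents that add atoms: none
Why: Dess–Martin oxidation converts hindered diaryl carbinols to ketones under mild conditions that spare benzylic ethers, the aryl bromide and electron-rich arenes.

Step 14
Reactants: 23 diaryl ketone
Product: 24 hydrazone of ketone 23 (E/Z mixture)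
Conditions: N2H4·H2O (excess), AcOH (cat.), n-BuOH, 110 °C
Reagents that add atoms: hydrazine, NN
Why: Acid-catalysed condensation of a benzophenone with excess hydrazine gives the free hydrazone; the heat compensates for the two ortho substituents, and nothing else in the molecule reacts with hydrazine.

Step 15
Reactants: 24 hydrazone
Product: 26 (2S,3S)-4-[(2S,3R)-6-bromo-2-(4-methoxyphenyl)-2,3-dihydrobenzofuran-3-yl]-3-(3,5-dimethoxyphenyl)-6-methoxy-2-(4-methoxyphenyl)-2,3-dihydrobenzofuran (ring B cis), via diaryldiazomethane 25 (not isolated)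
Conditions: MnO2, CH2Cl2, 0 °C; filter; Rh2(PTAD)4 (1 mol %, antipode chosen for the 3R configuration of ring B), CH2Cl2, 0 °C
Reagents that add atoms: none
Why: Hydrazone oxidation followed by dirhodium-catalysed intramolecular 1,5 C–H insertion of a donor/donor carbene into the activated OCH2Ar bond is a known enantioselective entry to cis-2,3-diaryl-2,3-dihydrobenzofurans, in which the chiral carboxylate catalyst fixes ring B C3 as R by reagent control and the concerted insertion places the two aryl groups cis.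

Step 16
Reactants: 26 ring B cis isomer
Product: 27 (2S,3S)-4-[(2R,3R)-6-bromo-2-(4-methoxyphenyl)-2,3-dihydrobenzofuran-3-yl]-3-(3,5-dimethoxyphenyl)-6-methoxy-2-(4-methoxyphenyl)-2,3-dihydrobenzofuran (ring B trans)
Conditions: CF3CO2H, CH2Cl2, 0 °C, stopped when 26 is consumed
Reagents that add atoms: none
Why: In this acid-catalysed thermodynamic equilibration, reversible SN1-type heterolysis of the benzylic C2–O bond gives a 4-methoxybenzyl cation that recloses 5-exo through the adjacent phenol faster than any arene can attack it, so ring B C2 should invert to the less strained trans (2R) arrangement while C3 and the already trans ring C stay as they are.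

Step 17
Reactants: 28 5-bromo-2-hydroxy-3-methoxybenzaldehyde; 19 4-methoxybenzyl chloride
Product: 29 5-bromo-3-methoxy-2-[(4-methoxybenzyl)oxy]benzaldehyde
Conditions: K2CO3, DMF, 50 °C
Reagents that add atoms: none
Why: Williamson etherification of the single phenol supplies the OCH2Ar insertion site for ring A.

Step 18
Reactants: 29 ring A aldehyde; 12 3,5-dimethoxyphenylmagnesium chloride
Product: 30 {5-bromo-3-methoxy-2-[(4-methoxybenzyl)oxy]phenyl}(3,5-dimethoxyphenyl)methanol (racemic)
Conditions: THF, 0 °C; aq NH4Cl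
Reagents that add atoms: none
Why: Grignard 1,2-addition to the aldehyde is much faster than any exchange at the aryl bromide, and the carbinol centre disappears in the next step.

Step 19
Reactants: 30 ring A carbinol
Product: 31 {5-bromo-3-methoxy-2-[(4-methoxybenzyl)oxy]phenyl}(3,5-dimethoxyphenyl)methanone
Conditions: Dess–Martin periodinane, CH2Cl2, rt
Reagents that add atoms: none
Why: Dess–Martin oxidation of a diaryl carbinol gives the benzophenone, as in step 13.

Step 20
Reactants: 31 ring A ketone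
Product: 32 hydrazone of ketone 31 (E/Z mixture)
Conditions: N2H4·H2O (excess), AcOH (cat.), EtOH, reflux
Reagents that add atoms: hydrazine, NN
Why: This is a routine hydrazone condensation of a 2-alkoxybenzophenone.

Step 21
Reactants: 32 ring A hydrazone
Product: 34 (2R,3S)-5-bromo-3-(3,5-dimethoxyphenyl)-7-methoxy-2-(4-methoxyphenyl)-2,3-dihydrobenzofuran (cis), via diaryldiazomethane 33 (not isolated)
Conditions: MnO2, CH2Cl2, 0 °C; filter; Rh2(S-PTAD)4 (1 mol %), CH2Cl2, 0 °C
Reagents that add atoms: none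
Why: This is the same donor/donor carbene 1,5 C–H insertion as in step 15, on the substrate type for which it was developed (2-benzyloxybenzophenone hydrazones), with Rh2(S-PTAD)4 setting C3 as S and the insertion giving the cis ring.

Step 22
Reactants: 34 ring A cis bromide
Product: 35 (2S,3S)-5-bromo-3-(3,5-dimethoxyphenyl)-7-methoxy-2-(4-methoxyphenyl)-2,3-dihydrobenzofuran (trans)
Conditions: CF3CO2H, CH2Cl2, 0 °C
Reagents that add atoms: none
Why: Acid-catalysed equilibration through reversible C2–O heterolysis, as in step 16, should invert only C2 and deliver the thermodynamically preferred trans isomer with C3 retained.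

Step 23
Reactants: 35 ring A trans bromide
Product: 36 (2S,3S)-3-(3,5-dimethoxyphenyl)-5-ethenyl-7-methoxy-2-(4-methoxyphenyl)-2,3-dihydrobenzofuran
Conditions: vinylboronic acid pinacol ester, PdCl2(dppf) (5 mol %), K2CO3, dioxane/H2O, 90 °C
Reagents that add atoms: vinylboronic acid pinacol ester, C=CB1OC(C)(C)C(C)(C)O1
Why: Suzuki–Miyaura vinylation of an aryl bromide is reliable on electron-rich arenes and leaves the dihydrobenzofuran stereocentres untouched.

Step 24
Reactants: 27 ring B/ring C bromide; 36 ring A styrene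
Product: 37 (2S,3S)-5-{(E)-2-[(2R,3R)-3-[(2S,3S)-3-(3,5-dimethoxyphenyl)-6-methoxy-2-(4-methoxyphenyl)-2,3-dihydrobenzofuran-4-yl]-2-(4-methoxyphenyl)-2,3-dihydrobenzofuran-6-yl]ethenyl}-3-(3,5-dimethoxyphenyl)-7-methoxy-2-(4-methoxyphenyl)-2,3-dihydrobenzofuran
Conditions: Pd(OAc)2 (10 mol %), P(o-tol)3, Et3N, DMF, 100 °C
Reagents that add atoms: none
Why: In this Mizoroki–Heck arylation of a terminal styrene, syn insertion at the unsubstituted carbon and syn β-hydride elimination give the E-stilbene, and each partner carries only one reactive site.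

Step 25
Reactants: 37 nona-O-methyl ether
Product: 38 CNP0265934.1, (2S,3S)-5-{(E)-2-[(2R,3R)-3-[(2S,3S)-3-(3,5-dihydroxyphenyl)-6-hydroxy-2-(4-hydroxyphenyl)-2,3-dihydrobenzofuran-4-yl]-2-(4-hydroxyphenyl)-2,3-dihydrobenzofuran-6-yl]ethenyl}-3-(3,5-dihydroxyphenyl)-2-(4-hydroxyphenyl)-2,3-dihydrobenzofuran-7-ol
Conditions: BBr3 (excess), CH2Cl2, −78 °C to 0 °C; MeOH then H2O quench
Reagents that add atoms: none
Why: Exhaustive aryl methyl ether cleavage with BBr3 is the customary last step for permethylated oligostilbenes, including 5-styryl-2,3-diaryldihydrobenzofurans; here the alkene is out of reach of every resorcinol ring, full boron complexation deactivates the arenes, and any transient C2–O opening should reclose to the trans rings already present.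

Compound list
1 | 1-(2,6-dihydroxy-4-methoxyphenyl)ethan-1-one | CC(=O)c1c(O)cc(OC)cc1O | starting material
2 | benzyl bromide | BrCc1ccccc1 | starting material
3 | 1-[2-(benzyloxy)-6-hydroxy-4-methoxyphenyl]ethan-1-one | CC(=O)c1c(O)cc(OC)cc1OCc1ccccc1 | intermediate
4 | (E)-1-[2-(benzyloxy)-6-hydroxy-4-methoxyphenyl]-3-(dimethylamino)prop-2-en-1-one | CN(C)/C=C/C(=O)c1c(O)cc(OC)cc1OCc1ccccc1 | intermediate
5 | 5-(benzyloxy)-7-methoxy-4H-chromen-4-one | O=c1ccoc2cc(OC)cc(OCc3ccccc3)c12 | intermediate
6 | 4-methoxyphenylboronic acid | COc1ccc(B(O)O)cc1 | starting material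
7 | (2S)-5-(benzyloxy)-7-methoxy-2-(4-methoxyphenyl)chroman-4-one | O=C1C[C@@H](c2ccc(OC)cc2)Oc2cc(OC)cc(OCc3ccccc3)c12 | intermediate
8 | (2S)-5-(benzyloxy)-4,7-dimethoxy-2-(4-methoxyphenyl)-2H-chromene | COC1=C[C@@H](c2ccc(OC)cc2)Oc2cc(OC)cc(OCc3ccccc3)c12 | intermediate
9 | methyl (2S,3S)-4-(benzyloxy)-6-methoxy-2-(4-methoxyphenyl)-2,3-dihydrobenzofuran-3-carboxylate | O(Cc1ccccc1)c1cc(OC)cc2c1[C@H](C(=O)OC)[C@@H](c1ccc(OC)cc1)O2 | intermediate
10 | (2S,3S)-4-(benzyloxy)-6-methoxy-2-(4-methoxyphenyl)-2,3-dihydrobenzofuran-3-carboxylic acid | O(Cc1ccccc1)c1cc(OC)cc2c1[C@H](C(=O)O)[C@@H](c1ccc(OC)cc1)O2 | intermediate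
11 | 1,3-dioxoisoindolin-2-yl (2S,3S)-4-(benzyloxy)-6-methoxy-2-(4-methoxyphenyl)-2,3-dihydrobenzofuran-3-carboxylate | O(Cc1ccccc1)c1cc(OC)cc2c1[C@H](C(=O)ON1C(=O)c3ccccc3C1=O)[C@@H](c1ccc(OC)cc1)O2 | intermediate
12 | 3,5-dimethoxyphenylmagnesium chloride | COc1cc(OC)cc([Mg]Cl)c1 | starting material
13 | (3,5-dimethoxyphenyl)zinc chloride | COc1cc(OC)cc([Zn]Cl)c1 | intermediate
14 | (2S,3S)-4-(benzyloxy)-3-(3,5-dimethoxyphenyl)-6-methoxy-2-(4-methoxyphenyl)-2,3-dihydrobenzofuran | O(Cc1ccccc1)c1cc(OC)cc2c1[C@H](c1cc(OC)cc(OC)c1)[C@@H](c1ccc(OC)cc1)O2 | intermediate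
15 | (2S,3S)-3-(3,5-dimethoxyphenyl)-6-methoxy-2-(4-methoxyphenyl)-2,3-dihydrobenzofuran-4-ol | Oc1cc(OC)cc2c1[C@H](c1cc(OC)cc(OC)c1)[C@@H](c1ccc(OC)cc1)O2 | intermediate
16 | (2S,3S)-3-(3,5-dimethoxyphenyl)-6-methoxy-2-(4-methoxyphenyl)-2,3-dihydrobenzofuran-4-yl trifluoromethanesulfonate | O=S(=O)(Oc1cc(OC)cc2c1[C@H](c1cc(OC)cc(OC)c1)[C@@H](c1ccc(OC)cc1)O2)C(F)(F)F | intermediate
17 | (2S,3S)-3-(3,5-dimethoxyphenyl)-6-methoxy-2-(4-methoxyphenyl)-2,3-dihydrobenzofuran-4-carbaldehyde | O=Cc1cc(OC)cc2c1[C@H](c1cc(OC)cc(OC)c1)[C@@H](c1ccc(OC)cc1)O2 | intermediate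
18 | 5-bromo-2-iodophenol | Oc1cc(Br)ccc1I | starting material
19 | 4-methoxybenzyl chloride | COc1ccc(CCl)cc1 | starting material
20 | 4-bromo-1-iodo-2-[(4-methoxybenzyl)oxy]benzene | COc1ccc(COc2cc(Br)ccc2I)cc1 | intermediate
21 | {4-bromo-2-[(4-methoxybenzyl)oxy]phenyl}magnesium chloride | COc1ccc(COc2cc(Br)ccc2[Mg]Cl)cc1 | intermediate
22 | {4-bromo-2-[(4-methoxybenzyl)oxy]phenyl}[(2S,3S)-3-(3,5-dimethoxyphenyl)-6-methoxy-2-(4-methoxyphenyl)-2,3-dihydrobenzofuran-4-yl]methanol, carbinol epimers | OC(c1ccc(Br)cc1OCc1ccc(OC)cc1)c1cc(OC)cc2c1[C@H](c1cc(OC)cc(OC)c1)[C@@H](c1ccc(OC)cc1)O2 | intermediate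
23 | {4-bromo-2-[(4-methoxybenzyl)oxy]phenyl}[(2S,3S)-3-(3,5-dimethoxyphenyl)-6-methoxy-2-(4-methoxyphenyl)-2,3-dihydrobenzofuran-4-yl]methanone | O=C(c1ccc(Br)cc1OCc1ccc(OC)cc1)c1cc(OC)cc2c1[C@H](c1cc(OC)cc(OC)c1)[C@@H](c1ccc(OC)cc1)O2 | intermediate
24 | hydrazone of 23, E/Z mixture | NN=C(c1ccc(Br)cc1OCc1ccc(OC)cc1)c1cc(OC)cc2c1[C@H](c1cc(OC)cc(OC)c1)[C@@H](c1ccc(OC)cc1)O2 | intermediate
25 | (2S,3S)-4-[{4-bromo-2-[(4-methoxybenzyl)oxy]phenyl}(diazo)methyl]-3-(3,5-dimethoxyphenyl)-6-methoxy-2-(4-methoxyphenyl)-2,3-dihydrobenzofuran | [N-]=[N+]=C(c1ccc(Br)cc1OCc1ccc(OC)cc1)c1cc(OC)cc2c1[C@H](c1cc(OC)cc(OC)c1)[C@@H](c1ccc(OC)cc1)O2 | intermediate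
26 | (2S,3S)-4-[(2S,3R)-6-bromo-2-(4-methoxyphenyl)-2,3-dihydrobenzofuran-3-yl]-3-(3,5-dimethoxyphenyl)-6-methoxy-2-(4-methoxyphenyl)-2,3-dihydrobenzofuran | Brc1ccc2c(c1)O[C@H](c1ccc(OC)cc1)[C@@H]2c1cc(OC)cc2c1[C@H](c1cc(OC)cc(OC)c1)[C@@H](c1ccc(OC)cc1)O2 | intermediate
27 | (2S,3S)-4-[(2R,3R)-6-bromo-2-(4-methoxyphenyl)-2,3-dihydrobenzofuran-3-yl]-3-(3,5-dimethoxyphenyl)-6-methoxy-2-(4-methoxyphenyl)-2,3-dihydrobenzofuran | Brc1ccc2c(c1)O[C@@H](c1ccc(OC)cc1)[C@@H]2c1cc(OC)cc2c1[C@H](c1cc(OC)cc(OC)c1)[C@@H](c1ccc(OC)cc1)O2 | intermediate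
28 | 5-bromo-2-hydroxy-3-methoxybenzaldehyde | O=Cc1cc(Br)cc(OC)c1O | starting material
29 | 5-bromo-3-methoxy-2-[(4-methoxybenzyl)oxy]benzaldehyde | O=Cc1cc(Br)cc(OC)c1OCc1ccc(OC)cc1 | intermediate
30 | {5-bromo-3-methoxy-2-[(4-methoxybenzyl)oxy]phenyl}(3,5-dimethoxyphenyl)methanol, racemic | OC(c1cc(OC)cc(OC)c1)c1cc(Br)cc(OC)c1OCc1ccc(OC)cc1 | intermediate
31 | {5-bromo-3-methoxy-2-[(4-methoxybenzyl)oxy]phenyl}(3,5-dimethoxyphenyl)methanone | O=C(c1cc(OC)cc(OC)c1)c1cc(Br)cc(OC)c1OCc1ccc(OC)cc1 | intermediate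
32 | hydrazone of 31, E/Z mixture | NN=C(c1cc(OC)cc(OC)c1)c1cc(Br)cc(OC)c1OCc1ccc(OC)cc1 | intermediate
33 | 5-bromo-1-[diazo(3,5-dimethoxyphenyl)methyl]-3-methoxy-2-[(4-methoxybenzyl)oxy]benzene | [N-]=[N+]=C(c1cc(OC)cc(OC)c1)c1cc(Br)cc(OC)c1OCc1ccc(OC)cc1 | intermediate
34 | (2R,3S)-5-bromo-3-(3,5-dimethoxyphenyl)-7-methoxy-2-(4-methoxyphenyl)-2,3-dihydrobenzofuran | COc1ccc([C@@H]2Oc3c(OC)cc(Br)cc3[C@@H]2c2cc(OC)cc(OC)c2)cc1 | intermediate
35 | (2S,3S)-5-bromo-3-(3,5-dimethoxyphenyl)-7-methoxy-2-(4-methoxyphenyl)-2,3-dihydrobenzofuran | COc1ccc([C@H]2Oc3c(OC)cc(Br)cc3[C@@H]2c2cc(OC)cc(OC)c2)cc1 | intermediate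
36 | (2S,3S)-3-(3,5-dimethoxyphenyl)-5-ethenyl-7-methoxy-2-(4-methoxyphenyl)-2,3-dihydrobenzofuran | COc1ccc([C@H]2Oc3c(OC)cc(C=C)cc3[C@@H]2c2cc(OC)cc(OC)c2)cc1 | intermediate
37 | nona-O-methyl ether of the target (ring A 2S,3S; ring B 2R,3R; ring C 2S,3S; E-alkene) | COc1ccc([C@H]2Oc3c(OC)cc(/C=C/c4ccc5c(c4)O[C@@H](c4ccc(OC)cc4)[C@@H]5c4cc(OC)cc5c4[C@H](c4cc(OC)cc(OC)c4)[C@@H](c4ccc(OC)cc4)O5)cc3[C@@H]2c2cc(OC)cc(OC)c2)cc1 | intermediate
38 | CNP0265934.1 | Oc1ccc([C@H]2Oc3c(O)cc(/C=C/c4ccc5c(c4)O[C@@H](c4ccc(O)cc4)[C@@H]5c4cc(O)cc5c4[C@H](c4cc(O)cc(O)c4)[C@@H](c4ccc(O)cc4)O5)cc3[C@@H]2c2cc(O)cc(O)c2)cc1 | target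

Total step count: 25.
Longest linear sequence: 17 (steps 1–10, 12–16, 24, 25).

Steps most likely to fail

**Risk 1, step 15.** The carbene carbon sits between two ortho-substituted arenes in a substrate that is already chiral.
- Insertion may be slow enough for azine formation.
- The carbene may attack the neighbouring dimethoxyphenyl ring of ring C.
- The catalyst and substrate facial preferences may be mismatched.
- Sluggish condensation in step 14 belongs to the same weak point.

The fallback closes ring B through its C–O bond instead of its C–C bond, sets out from ketone 23 and returns at 27. Ketone 23 is methylenated with dimethylsulfonium methylide (Corey–Chaykovsky) to the 2,2-diaryloxirane F1. ZnI2 then brings about a Meinwald rearrangement to the diarylacetaldehyde F2, and 4-methoxyphenylmagnesium bromide adds to give the 1,2,2-triarylethanol F3. CF3CO2H with anisole as cation trap removes the 4-methoxybenzyl group and ionises the benzylic alcohol, so the freed phenol closes the ring to the trans arrangement. Ring B C3 is then under substrate control only, so 27 must be separated by chromatography from the ring B (2S,3S) diastereomer F4.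

**Risk 2, step 7.** Capture of the stabilised, crowded benzylic C3 radical by nickel may lag behind radical dimerisation. It may also lag behind β-scission of the C2–O bond, and the facial selectivity may erode.

The fallback replaces radical–metal coupling by a polar 1,2-metallate shift, sets out from 11 and returns at 14. Nickel-catalysed decarboxylative borylation of 11 (NiCl2·6H2O, bipyridine ligand, B2pin2/MeLi, MgBr2·OEt2) gives the trans C3 pinacol boronate F5. Addition of 3,5-dimethoxyphenyllithium at −78 °C forms the boronate complex. One equivalent of NBS then triggers bromination of the activated aryl ring, stereoretentive migration of C3 and loss of the boron unit, giving 14.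

**Risk 3, step 4.**
- The anisyl group may shift from C2 to C3 in place of C4a.
- The iodinated intermediate may eliminate instead of rearranging.
- The iodine reagent may attack C6 or C8 of the very electron-rich benzo ring, before or after contraction.
- Acid may open the pyranone by retro-oxa-Michael reaction and erode C2.

The fallback keeps the same C4a shift and the same ring contraction but drives it from a carbene instead of an oxidant; it sets out from 7 and returns at 9. Enolisation of 7 at −78 °C (LiHMDS) and acylation with 2,2,2-trifluoroethyl trifluoroacetate give the 3-trifluoroacetyl flavanone F6. Detrifluoroacetylative diazo transfer (MsN3, Et3N) gives the 3-diazoflavanone F7. Irradiation in methanol induces the Wolff rearrangement of this conformationally locked cyclic diazo ketone. Methanol traps the ketene, giving mainly the cis ester F8 by protonation anti to the aryl group, and NaOMe in MeOH equilibrates it to the trans ester 9.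

Further compounds
F1 | step 15 | 2-{4-bromo-2-[(4-methoxybenzyl)oxy]phenyl}-2-[(2S,3S)-3-(3,5-dimethoxyphenyl)-6-methoxy-2-(4-methoxyphenyl)-2,3-dihydrobenzofuran-4-yl]oxirane (epimers) | C1OC1(c1ccc(Br)cc1OCc1ccc(OC)cc1)c1cc(OC)cc2c1[C@H](c1cc(OC)cc(OC)c1)[C@@H](c1ccc(OC)cc1)O2
F2 | step 15 | 2-{4-bromo-2-[(4-methoxybenzyl)oxy]phenyl}-2-[(2S,3S)-3-(3,5-dimethoxyphenyl)-6-methoxy-2-(4-methoxyphenyl)-2,3-dihydrobenzofuran-4-yl]acetaldehyde (epimers) | O=CC(c1ccc(Br)cc1OCc1ccc(OC)cc1)c1cc(OC)cc2c1[C@H](c1cc(OC)cc(OC)c1)[C@@H](c1ccc(OC)cc1)O2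
F3 | step 15 | 2-{4-bromo-2-[(4-methoxybenzyl)oxy]phenyl}-2-[(2S,3S)-3-(3,5-dimethoxyphenyl)-6-methoxy-2-(4-methoxyphenyl)-2,3-dihydrobenzofuran-4-yl]-1-(4-methoxyphenyl)ethan-1-ol (diastereomer mixture) | OC(c1ccc(OC)cc1)C(c1ccc(Br)cc1OCc1ccc(OC)cc1)c1cc(OC)cc2c1[C@H](c1cc(OC)cc(OC)c1)[C@@H](c1ccc(OC)cc1)O2
F4 | step 15 | (2S,3S)-4-[(2S,3S)-6-bromo-2-(4-methoxyphenyl)-2,3-dihydrobenzofuran-3-yl]-3-(3,5-dimethoxyphenyl)-6-methoxy-2-(4-methoxyphenyl)-2,3-dihydrobenzofuran | Brc1ccc2c(c1)O[C@H](c1ccc(OC)cc1)[C@H]2c1cc(OC)cc2c1[C@H](c1cc(OC)cc(OC)c1)[C@@H](c1ccc(OC)cc1)O2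
F5 | step 7 | 2-[(2S,3S)-4-(benzyloxy)-6-methoxy-2-(4-methoxyphenyl)-2,3-dihydrobenzofuran-3-yl]-4,4,5,5-tetramethyl-1,3,2-dioxaborolane | O(Cc1ccccc1)c1cc(OC)cc2c1[C@H](B1OC(C)(C)C(C)(C)O1)[C@@H](c1ccc(OC)cc1)O2
F6 | step 4 | (2S)-5-(benzyloxy)-7-methoxy-2-(4-methoxyphenyl)-3-(trifluoroacetyl)chroman-4-one | O=C1C(C(=O)C(F)(F)F)[C@@H](c2ccc(OC)cc2)Oc2cc(OC)cc(OCc3ccccc3)c12
F7 | step 4 | (2R)-5-(benzyloxy)-3-diazo-7-methoxy-2-(4-methoxyphenyl)chroman-4-one | O=C1C(=[N+]=[N-])[C@@H](c2ccc(OC)cc2)Oc2cc(OC)cc(OCc3ccccc3)c12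
F8 | step 4 | methyl (2S,3R)-4-(benzyloxy)-6-methoxy-2-(4-methoxyphenyl)-2,3-dihydrobenzofuran-3-carboxylate | O(Cc1ccccc1)c1cc(OC)cc2c1[C@@H](C(=O)OC)[C@@H](c1ccc(OC)cc1)O2
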